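## Retrosynthetic overview

1. The C8–CH2–pyrone bridge is cut last: target 18 = chromene 11 + pyrone 15 + one CH2 from iminium salt 16, joined at the only free arene carbon of 11.
2. The 2,2-dimethyl-2H-pyran ring is not closed in its final size. It is grown from the 2,3-dihydrofuran ring of carbinol 7 (O1, C2, C3 and the two arene carbons) by a selenium-driven 1,2-shift that inserts the CMe2 carbon between O1 and C2 (five to six atoms, step 4). Selenoxide elimination then sets C3=C4.
3. Enabling feature: in 7 the ring oxygen O1 is para to the isobutyryl carbonyl on the benzene ring, so it can leave from C2 and return as a nucleophile, and the side-chain carbon on C2 is a tertiary CMe2 centre. Return of O1 to that carbon (tertiary C–O, secondary C–Se) is downhill, and because C2 of the new ring is quaternary, elimination can only go towards C4.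
4. 7 comes from C-prenylated phlorisobutyrophenone 5 (epoxidation, 5-exo closure by the para phenoxide), 5 from phloroglucinol, and 15 from a β-keto ester dianion.
5. Ring order: benzene (bought) → dihydrofuran (step 3) → pyran by ring expansion (step 4) → pyrone (step 7) → union (step 8).

Key step: step 4

Remark on stereochemistry: the target has no stereocentre; 6, 7, 8, 9, 10 and 14 each carry one carbon stereocentre that is formed racemic and is erased later (10 is in addition a mixture of epimers at selenium), so their SMILES carry no stereodescriptors.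

## Route

Step 1
Reactants: 1 phloroglucinol; 2 isobutyryl chloride
Product: 3 2-methyl-1-(2,4,6-trihydroxyphenyl)propan-1-one
Conditions: AlCl3 (3 equiv), PhNO2, 60 °C; ice/aq. HCl work-up
Reagents that add atoms: none
Why: Friedel–Crafts C-acylation of the symmetric triol should stop at the mono-ketone because the first acyl group deactivates the ring.

Step 2
Reactants: 3 2-methyl-1-(2,4,6-trihydroxyphenyl)propan-1-one; 4 prenyl bromide
Product: 5 2-methyl-1-[2,4,6-trihydroxy-3-(3-methylbut-2-en-1-yl)phenyl]propan-1-one
Conditions: 4 (0.9 equiv), KOH (1.0 equiv), H2O, 0 °C → rt; acidify, recover unreacted 3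
Reagents that add atoms: none
Why: SN2 C-alkylation of the ambident phloroglucinolate in water (protic medium favours carbon over oxygen) should place one prenyl group on one of the two equivalent ring CH positions, a deficit of bromide limiting double alkylation.

Step 3
Reactants: 5 2-methyl-1-[2,4,6-trihydroxy-3-(3-methylbut-2-en-1-yl)phenyl]propan-1-one
Product: 7 rac-1-[4,6-dihydroxy-2-(2-hydroxypropan-2-yl)-2,3-dihydro-1-benzofuran-5-yl]-2-methylpropan-1-one, via epoxide 6 (not isolated)
Conditions: DMDO (1.05 equiv, acetone solution), acetone, −30 °C; then K2CO3 (0.2 equiv), MeOH, 0 °C → rt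
Reagents that add atoms: dimethyldioxirane CC1(C)OO1
Why: Neutral alkene epoxidation followed by base-mediated 5-exo-tet epoxide opening, in which the most acidic hydroxyl (para to the ketone, not hydrogen-bonded) is ionised and attacks the secondary epoxide carbon with inversion, should fix the ether oxygen para to the acyl group and give racemic 7.

Step 4
Reactants: 7 rac-1-[4,6-dihydroxy-2-(2-hydroxypropan-2-yl)-2,3-dihydro-1-benzofuran-5-yl]-2-methylpropan-1-one
Product: 9 rac-1-[5,7-dihydroxy-2,2-dimethyl-3-(phenylselanyl)-3,4-dihydro-2H-chromen-6-yl]-2-methylpropan-1-one, via tertiary selenide 8 (not isolated)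
Conditions: PhSeH (1.3 equiv), ZnI2 (1.0 equiv), ClCH2CH2Cl, 0 °C → rt, N2, dark; then TsOH·H2O (0.2 equiv), 40 °C
Reagents that add atoms: benzeneselenol [SeH]c1ccccc1
Why: Proposed new method: ZnI2 ionises the tertiary carbinol and the resulting cation is trapped by the soft selenol as tertiary selenide 8 (Lewis-acid substitution of tertiary alcohols by thiols and selenols is the known model, and Markovnikov capture should outrun proton loss as it does when hydrogen halides add to isopropenyl-dihydrobenzofurans). Acid then activates the ring oxygen, a good leaving group because it is the para-acyl phenol oxygen; selenium displaces it from C2 with inversion to a seleniranium ion and the released phenol oxygen re-closes on the tertiary carbon, so the five-membered ring becomes the six-membered ring with the CMe2 carbon inserted between O1 and the old C2. The closest known reaction type is the acid-catalysed kinetic-to-thermodynamic ring expansion of 2-(1-phenylselanylalkyl)tetrahydrofurans to 3-(phenylselanyl)tetrahydropyrans through seleniranium ions (and the analogous 1,2-phenylsulfanyl shift); new here are the aryl ether oxygen as leaving and returning group and the tandem with the selenation. The pyran ring closes in the 6-endo mode by Markovnikov opening of the seleniranium ion at its tertiary carbon, driven by the tertiary C–O and secondary C–Se bonds of 9 against the secondary C–O and tertiary C–Se bonds of 8. The one new stereocentre (C3) results from anti opening of the seleniranium ion, is racemic and is erased in step 5, so no control element is needed. The step needs chemoselectivity (selenol capture and re-closure before proton loss or selenophilic collapse to the prenyl arene), for which the soft nucleophile is used in small excess at low temperature under N2, and regioselectivity between the two hydroxyls flanking the side chain, which should favour the free para oxygen because the ortho hydroxyl is engaged in the hydrogen-bond/zinc chelate with the ketone.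

Step 5
Reactants: 9 rac-1-[5,7-dihydroxy-2,2-dimethyl-3-(phenylselanyl)-3,4-dihydro-2H-chromen-6-yl]-2-methylpropan-1-one
Product: 11 1-(5,7-dihydroxy-2,2-dimethyl-2H-chromen-6-yl)-2-methylpropan-1-one, via selenoxide 10 (not isolated)
Conditions: H2O2 (30% aq., 3 equiv), pyridine (2 equiv), CH2Cl2, 0 °C → rt
Reagents that add atoms: none
Why: Selenide oxidation and selenoxide syn-elimination should give only the conjugated C3=C4 alkene, because C2 is quaternary and the only β-hydrogens are at C4.

Step 6
Reactants: 12 methyl 3-oxopentanoate; 13 N-methoxy-N-methylpropanamide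
Product: 14 rac-methyl 4-methyl-3,5-dioxoheptanoate
Conditions: LiN(iPr)2 (2.2 equiv), THF, −78 → 0 °C; then 13 (1.0 equiv), −78 → 0 °C; aq. HCl
Reagents that add atoms: none
Why: Claisen-type γ-acylation of the β-keto ester dianion at its more reactive terminal carbanion with an N-methoxy-N-methylamide should stop at the ketone, since the chelated tetrahedral adduct survives until work-up.

Step 7
Reactants: 14 rac-methyl 4-methyl-3,5-dioxoheptanoate
Product: 15 6-ethyl-4-hydroxy-5-methyl-2H-pyran-2-one
Conditions: DBU (1.0 equiv), toluene, 80 °C; aq. HCl work-up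
Reagents that add atoms: none
Why: Base-mediated lactonisation of the 3,5-diketo ester (enol oxygen of the C5 ketone attacks the ester, methanol is lost) should give the aromatic 4-hydroxy-2-pyrone.

Step 8
Reactants: 15 6-ethyl-4-hydroxy-5-methyl-2H-pyran-2-one; 16 N,N-dimethylmethyleneiminium iodide (Eschenmoser's salt); 11 1-(5,7-dihydroxy-2,2-dimethyl-2H-chromen-6-yl)-2-methylpropan-1-one
Product: 18 3-{[5,7-dihydroxy-2,2-dimethyl-6-(2-methylpropanoyl)-2H-chromen-8-yl]methyl}-6-ethyl-4-hydroxy-5-methyl-2H-pyran-2-one, via Mannich base 17 (not isolated)
Conditions: 16 (1.0 equiv), CH2Cl2, 0 °C → rt; then 11 (1.0 equiv), MeCN, 60 °C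
Reagents that add atoms: none
Why: Mannich aminomethylation at pyrone C3, thermal loss of dimethylamine to the 3-methylenepyran-2,4-dione and Friedel–Crafts-type conjugate addition of the only free ring carbon (C8) of 11 should build the methylene bridge.

## Compound list

1 | phloroglucinol (benzene-1,3,5-triol) | Oc1cc(O)cc(O)c1 | starting material
2 | isobutyryl chloride (2-methylpropanoyl chloride) | CC(C)C(Cl)=O | starting material
3 | 2-methyl-1-(2,4,6-trihydroxyphenyl)propan-1-one | CC(C)C(=O)c1c(O)cc(O)cc1O | intermediate
4 | prenyl bromide (1-bromo-3-methylbut-2-ene) | CC(C)=CCBr | starting material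
5 | 2-methyl-1-[2,4,6-trihydroxy-3-(3-methylbut-2-en-1-yl)phenyl]propan-1-one | CC(C)C(=O)c1c(O)cc(O)c(CC=C(C)C)c1O | intermediate
6 | rac-1-{3-[(3,3-dimethyloxiran-2-yl)methyl]-2,4,6-trihydroxyphenyl}-2-methylpropan-1-one (epoxide, not isolated) | CC(C)C(=O)c1c(O)cc(O)c(CC2OC2(C)C)c1O | intermediate
7 | rac-1-[4,6-dihydroxy-2-(2-hydroxypropan-2-yl)-2,3-dihydro-1-benzofuran-5-yl]-2-methylpropan-1-one | CC(C)C(=O)c1c(O)cc2c(c1O)CC(O2)C(C)(C)O | intermediate
8 | rac-1-{4,6-dihydroxy-2-[2-(phenylselanyl)propan-2-yl]-2,3-dihydro-1-benzofuran-5-yl}-2-methylpropan-1-one (tertiary selenide, not isolated) | CC(C)C(=O)c1c(O)cc2c(c1O)CC(O2)C(C)(C)[Se]c1ccccc1 | intermediate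
9 | rac-1-[5,7-dihydroxy-2,2-dimethyl-3-(phenylselanyl)-3,4-dihydro-2H-chromen-6-yl]-2-methylpropan-1-one | CC(C)C(=O)c1c(O)cc2c(c1O)CC([Se]c1ccccc1)C(C)(C)O2 | intermediate
10 | 1-[3-(benzeneseleninyl)-5,7-dihydroxy-2,2-dimethyl-3,4-dihydro-2H-chromen-6-yl]-2-methylpropan-1-one (selenoxide, mixture of diastereomers, not isolated) | CC(C)C(=O)c1c(O)cc2c(c1O)CC([Se](=O)c1ccccc1)C(C)(C)O2 | intermediate
11 | 1-(5,7-dihydroxy-2,2-dimethyl-2H-chromen-6-yl)-2-methylpropan-1-one | CC(C)C(=O)c1c(O)cc2c(c1O)C=CC(C)(C)O2 | intermediate
12 | methyl 3-oxopentanoate | CCC(=O)CC(=O)OC | starting material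
13 | N-methoxy-N-methylpropanamide | CCC(=O)N(C)OC | starting material
14 | rac-methyl 4-methyl-3,5-dioxoheptanoate | CCC(=O)C(C)C(=O)CC(=O)OC | intermediate
15 | 6-ethyl-4-hydroxy-5-methyl-2H-pyran-2-one | CCc1oc(=O)cc(O)c1C | intermediate
16 | N,N-dimethylmethyleneiminium iodide (Eschenmoser's salt) | C=[N+](C)C.[I-] | starting material
17 | 3-[(dimethylamino)methyl]-6-ethyl-4-hydroxy-5-methyl-2H-pyran-2-one (Mannich base, not isolated) | CCc1oc(=O)c(CN(C)C)c(O)c1C | intermediate
18 | 3-{[5,7-dihydroxy-2,2-dimethyl-6-(2-methylpropanoyl)-2H-chromen-8-yl]methyl}-6-ethyl-4-hydroxy-5-methyl-2H-pyran-2-one | CCc1oc(=O)c(Cc2c(O)c(C(=O)C(C)C)c(O)c3c2OC(C)(C)C=C3)c(O)c1C | target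

## Step count and risks

Total step count: 8. Longest linear sequence: 6 steps (1, 2, 3, 4, 5, 8); the pyrone branch (6, 7) joins in step 8.

Steps most likely to fail:

1. Step 4 (proposed new method). The tertiary cation may lose a proton instead of being trapped, which leads on to aromatisation to a 2-isopropylbenzofuran. The seleniranium ion may collapse by selenophilic attack back to the prenyl arene. Re-closure may also occur through the neighbouring chelated hydroxyl, scrambling the position of the ring oxygen. The fallback uses known chemistry, sets out from 3 and comes back at 11. The para hydroxyl of 3, the only one not chelated to the ketone, is O-alkylated with 3-chloro-3-methylbut-1-yne (K2CO3, KI, CuI cat., acetone, 60 °C) to the aryl propargyl ether 1-{2,6-dihydroxy-4-[(2-methylbut-3-yn-2-yl)oxy]phenyl}-2-methylpropan-1-one F1. Heating F1 (xylene, 140 °C) should give 11 directly by aromatic Claisen rearrangement, 1,5-hydrogen shift and oxa-6π electrocyclisation, so that steps 2 to 5 are not needed and the route continues with step 8.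

2. Step 3. The oxidant may attack the electron-rich phloroglucinol nucleus in competition with the alkene, and the epoxide may be opened by the ortho hydroxyl or at its tertiary carbon (6-endo), eroding chemo- and regioselectivity. The fallback sets out from 3 and comes back at 9. 3 is annulated without any oxidant with (E)-1,4-dibromo-2-methylbut-2-ene (K2CO3, acetone, rt): C-alkylation through the less hindered CH2Br and SN2' closure by the para phenoxide should give rac-1-[4,6-dihydroxy-2-(prop-1-en-2-yl)-2,3-dihydro-1-benzofuran-5-yl]-2-methylpropan-1-one F2. Under the conditions of step 4 (PhSeH, TsOH·H2O, ClCH2CH2Cl), Markovnikov protonation of the isopropenyl group of F2 gives the same tertiary cation and hence 8 and then 9.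

3. Step 5. Electrophilic selenium by-products of the elimination may add back to the new styrene-type double bond or substitute the free, strongly activated C8 position, and the phenol may be over-oxidised. The fallback sets out from 9 and comes back at 18 by changing the order of events. 9 is first coupled with 15 and 16 under the conditions of step 8 (through 17) to give rac-3-{[5,7-dihydroxy-2,2-dimethyl-6-(2-methylpropanoyl)-3-(phenylselanyl)-3,4-dihydro-2H-chromen-8-yl]methyl}-6-ethyl-4-hydroxy-5-methyl-2H-pyran-2-one F3, in which no arene CH is left. Oxidation and syn-elimination of F3 (H2O2, pyridine, CH2Cl2, 0 °C → rt) should then give 18 directly.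

Further compounds
F1 | step 4 | 1-{2,6-dihydroxy-4-[(2-methylbut-3-yn-2-yl)oxy]phenyl}-2-methylpropan-1-one | CC(C)C(=O)c1c(O)cc(OC(C)(C)C#C)cc1O
F2 | step 3 | rac-1-[4,6-dihydroxy-2-(prop-1-en-2-yl)-2,3-dihydro-1-benzofuran-5-yl]-2-methylpropan-1-one | CC(C)C(=O)c1c(O)cc2c(c1O)CC(O2)C(C)=C
F3 | step 5 | rac-3-{[5,7-dihydroxy-2,2-dimethyl-6-(2-methylpropanoyl)-3-(phenylselanyl)-3,4-dihydro-2H-chromen-8-yl]methyl}-6-ethyl-4-hydroxy-5-methyl-2H-pyran-2-one | CCc1oc(=O)c(Cc2c(O)c(C(=O)C(C)C)c(O)c3c2OC(C)(C)C([Se]c2ccccc2)C3)c(O)c1C
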